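**Retrosynthetic overview** (numbering: C1 lactone C=O, C2, C3 = ring CH–OO, C4 = C(CH3)–O, C5 = ring CH2, C6 = C(CH3)(chain)–OO)
1. Plakortolide L ⇐ lactonisation O–C1 (last ring) ⇐ C4 formate ⇐ Baeyer–Villiger oxidation of a C4 aldehyde (retention at C4).
2. 4-Formyl-1,2-dioxane ⇐ formal [3+3] annulation that makes O–C6 and C3–C4 in one operation: formylcyclopropane (C4–C5–C6) + silyl peroxyacetal (O–O–C3), under chiral silylium catalysis.
3. Enabling feature: in the 1,2-dioxane ring the fully substituted C4 and C6 flank the single CH2 (C5), so C4–C5–C6 folds back into a cyclopropane whose strained C4–C6 bond is polarised by a formyl group on C4 (the masked lactone oxygen); C3, the peroxide-bearing ring CH that is β to C1, is an acetal-level carbon.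
4. Cyclopropane ⇐ Charette cyclopropanation of an (E)-tetrasubstituted allylic alcohol ⇐ Negishi coupling of an enol tosylate with the 12-phenyldodecyl chain.
5. Ring order: cyclopropane (temporary) → 1,2-dioxane (step 9) → γ-lactone (step 11).

Key step: step 9

Assumption: the Charette reagent is taken to attack the same alkene face (relative to the CH2OH-bearing carbon) as with (E)-disubstituted allylic alcohols, which calls for the (4S,5S) ligand; the sense of induction of the chiral counteranion in step 9 cannot be predicted from a model, so the catalyst antipode that delivers the (3S,4S) pair is the one meant.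

**Step 1**
Reactants: 1 phenylmagnesium bromide; 2 1,12-dibromododecane
Product: 3 (12-bromododecyl)benzene
Conditions: 2 (3 equiv), Li2CuCl4 (3 mol %), THF, 0 → 23 °C, slow addition of 1
Reagents that add atoms: none
Why: Copper-catalysed Kumada-type sp2–sp3 coupling of an aryl Grignard reagent with a primary alkyl bromide, the excess of 2 keeping the second bromide untouched.

**Step 2**
Reactants: 4 methyl 2-methyl-3-oxobutanoate
Product: 5 methyl (E)-2-methyl-3-(tosyloxy)but-2-enoate
Conditions: TsCl, N-methylimidazole, Et3N, MeCN, 0 °C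
Reagents that add atoms: p-toluenesulfonyl chloride, Cc1ccc(cc1)S(=O)(=O)Cl
Why: O-Sulfonylation of the β-keto ester enolate under non-chelating amine conditions should give the (E)-enol tosylate (ester and OTs trans), the geometry that later fixes C6 and is therefore checked before use.

**Step 3**
Reactants: 3 (12-bromododecyl)benzene; 5 methyl (E)-2-methyl-3-(tosyloxy)but-2-enoate
Product: 7 methyl (E)-2,3-dimethyl-15-phenylpentadec-2-enoate, via (12-phenyldodecyl)zinc bromide 6 (not isolated)
Conditions: Zn dust, LiCl, THF, 50 °C; then 5, PdCl2(dppf) (3 mol %), THF, 60 °C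
Reagents that add atoms: none
Why: Negishi coupling, in which zinc insertion into the primary bromide is followed by stereoretentive palladium-catalysed substitution of the activated enol tosylate, so the chain ends up trans to the ester.

**Step 4**
Reactants: 7 methyl (E)-2,3-dimethyl-15-phenylpentadec-2-enoate
Product: 8 (E)-2,3-dimethyl-15-phenylpentadec-2-en-1-ol
Conditions: DIBAL-H (2.5 equiv), CH2Cl2, −78 → 0 °C; aqueous potassium sodium tartrate work-up
Reagents that add atoms: none
Why: 1,2-Reduction of the enoate by DIBAL-H gives the allylic alcohol without touching the geometry of the tetrasubstituted alkene.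

**Step 5**
Reactants: 8 (E)-2,3-dimethyl-15-phenylpentadec-2-en-1-ol
Product: 9 [(1R,2R)-1,2-dimethyl-2-(12-phenyldodecyl)cyclopropyl]methanol
Conditions: Et2Zn, CH2I2, DME, (4S,5S)-2-butyl-N,N,N′,N′-tetramethyl-1,3,2-dioxaborolane-4,5-dicarboxamide (1.2 equiv), CH2Cl2, −10 → 23 °C; aqueous work-up
Reagents that add atoms: diiodomethane, ICI
Why: Charette asymmetric Simmons–Smith cyclopropanation, in which the zinc carbenoid is delivered through the allylic alkoxide bound to the chiral dioxaborolane and adds stereospecifically syn, so the (E) geometry and the ligand together set (1R,2R), of which only the C2 centre (later C6) matters.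

**Step 6**
Reactants: 9 [(1R,2R)-1,2-dimethyl-2-(12-phenyldodecyl)cyclopropyl]methanol
Product: 10 (1R,2R)-1,2-dimethyl-2-(12-phenyldodecyl)cyclopropane-1-carbaldehyde
Conditions: Dess–Martin periodinane, CH2Cl2, 0 → 23 °C
Reagents that add atoms: none
Why: Dess–Martin oxidation of the neopentyl-type primary alcohol gives an aldehyde without α-hydrogen, so neither stereocentre can epimerise.

**Step 7**
Reactants: 11 dimethyl (E)-hex-3-enedioate
Product: 13 methyl 3-hydroperoxy-3-methoxypropanoate (racemic), via carbonyl oxide 12 (not isolated)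
Conditions: O3, CH2Cl2/MeOH (4:1), −78 °C; N2 purge; cold chromatography
Reagents that add atoms: ozone, [O-][O+]=O; methanol, CO
Why: Ozonolysis with Criegee cleavage of the symmetric alkene and trapping of carbonyl oxide 12 by methanol gives the α-methoxy hydroperoxide, the symmetry of 11 removing any regiochemical issue.

**Step 8**
Reactants: 13 methyl 3-hydroperoxy-3-methoxypropanoate
Product: 14 methyl 3-methoxy-3-[(triethylsilyl)peroxy]propanoate (racemic)
Conditions: Et3SiCl, imidazole, DMF, 0 °C
Reagents that add atoms: chlorotriethylsilane, CC[Si](Cl)(CC)CC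
Why: O-Silylation of the hydroperoxide under mild imidazole conditions masks the OOH proton and installs the silicon that later ionises the acetal.

**Step 9**
Reactants: 10 (1R,2R)-1,2-dimethyl-2-(12-phenyldodecyl)cyclopropane-1-carbaldehyde; 14 methyl 3-methoxy-3-[(triethylsilyl)peroxy]propanoate
Product: 16 methyl 2-[(3S,4S,6S)-4-formyl-4,6-dimethyl-6-(12-phenyldodecyl)-1,2-dioxan-3-yl]acetate, via silyl enol ether peroxyacetal 15 (not isolated)
Conditions: 14 (1.5 equiv), chiral N-triflyl imidodiphosphorimidate (IDPi) acid (3 mol %, antipode as in the remark), methallyltrimethylsilane (10 mol %, silylates the acid), CH2Cl2, −78 → −40 °C, slow addition of 10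
Reagents that add atoms: none
Why: Proposed new method: the silylated acid (R3Si+ paired with the confined chiral anion) converts the formyl group of 10 into a silyloxocarbenium ion, which makes the strained C4–C6 bond a homo-Michael acceptor; the silylated peroxide oxygen of 14 attacks the quaternary C6 from the rear with inversion and the ring opens to enol silane 15, after which the silicon on the peroxide moves to the acetal OMe, Et3SiOMe leaves and the enol silane carbon C4 adds to the peroxycarbenium carbon C3. The closest known reaction types are the Lewis-acid formal [3+3] annulation of donor–acceptor cyclopropanes with nitrones (heteroatom attack with inversion, then Mannich-type closure), the capture of tertiary cations by silyl peroxides in peroxycarbenium [3+2] annulations, the Mukaiyama-type addition of enol silanes to peroxycarbenium ions, and silylium catalysis with confined chiral counteranions in Mukaiyama aldol reactions. The only ring closed is the 1,2-dioxane, by 6-(enolexo)-endo-trig attack through a chair in which the (E)-peroxycarbenium places CH2CO2Me equatorial and the enol carbon axial, so that CH2CO2Me and CHO end up cis. C6 is set by stereospecific inversion of the (2R) cyclopropane carbon of 10 (substrate control), whereas C3 and C4 are set together in the ring closure by the chiral counteranion (catalyst control), because the CH3/CH2R pair at C6 cannot bias the chair; C1 of 10 and the acetal carbon of 14 are planar at the bond-forming stage, so their configurations do not matter. The step needs attack at C6 instead of C5 and loss of methoxide instead of peroxide from the acetal: the first is secured by the tertiary, cation-stabilising C6 and the non-nucleophilic counteranion, the second by the more basic ether oxygen and by silicon delivered from the neighbouring peroxide oxygen.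

**Step 10**
Reactants: 16 methyl 2-[(3S,4S,6S)-4-formyl-4,6-dimethyl-6-(12-phenyldodecyl)-1,2-dioxan-3-yl]acetate
Product: 17 methyl 2-[(3S,4S,6S)-4-(formyloxy)-4,6-dimethyl-6-(12-phenyldodecyl)-1,2-dioxan-3-yl]acetate
Conditions: mCPBA (1.5 equiv), CH2Cl2, 0 → 23 °C
Reagents that add atoms: 3-chloroperoxybenzoic acid, OOC(=O)c1cccc(Cl)c1
Why: Baeyer–Villiger oxidation of an aldehyde with a quaternary α-carbon, in whose Criegee adduct the tertiary C4 should migrate with retention and turn C4–CHO into C4–OCHO, while the dialkyl peroxide and the ester are inert to the peracid.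

**Step 11**
Reactants: 17 methyl 2-[(3S,4S,6S)-4-(formyloxy)-4,6-dimethyl-6-(12-phenyldodecyl)-1,2-dioxan-3-yl]acetate
Product: 19 plakortolide L [(3S,4aS,7aS)-3,4a-dimethyl-3-(12-phenyldodecyl)tetrahydro-3H-furo[3,2-c][1,2]dioxin-6(4H)-one], via hydroxy ester 18 (not isolated)
Conditions: p-TsOH·H2O (10 mol %), MeOH, 0 → 23 °C
Reagents that add atoms: none
Why: Acid-catalysed transesterification frees the tertiary alcohol from its formate and the cis-disposed γ-hydroxy ester 18 lactonises (5-exo-trig acyl substitution) to the cis-fused γ-lactone without touching any stereocentre, base being avoided to exclude Kornblum–DeLaMare cleavage.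

**Compound list**
1 | phenylmagnesium bromide | Br[Mg]c1ccccc1 | starting material
2 | 1,12-dibromododecane | BrCCCCCCCCCCCCBr | starting material
3 | (12-bromododecyl)benzene | BrCCCCCCCCCCCCc1ccccc1 | intermediate
4 | methyl 2-methyl-3-oxobutanoate | COC(=O)C(C)C(C)=O | starting material
5 | methyl (E)-2-methyl-3-(tosyloxy)but-2-enoate | COC(=O)/C(C)=C(C)/OS(=O)(=O)c1ccc(C)cc1 | intermediate
6 | (12-phenyldodecyl)zinc bromide | Br[Zn]CCCCCCCCCCCCc1ccccc1 | intermediate
7 | methyl (E)-2,3-dimethyl-15-phenylpentadec-2-enoate | COC(=O)/C(C)=C(C)/CCCCCCCCCCCCc1ccccc1 | intermediate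
8 | (E)-2,3-dimethyl-15-phenylpentadec-2-en-1-ol | OC/C(C)=C(C)/CCCCCCCCCCCCc1ccccc1 | intermediate
9 | [(1R,2R)-1,2-dimethyl-2-(12-phenyldodecyl)cyclopropyl]methanol | C[C@@]1(CCCCCCCCCCCCc2ccccc2)C[C@@]1(C)CO | intermediate
10 | (1R,2R)-1,2-dimethyl-2-(12-phenyldodecyl)cyclopropane-1-carbaldehyde | C[C@@]1(CCCCCCCCCCCCc2ccccc2)C[C@@]1(C)C=O | intermediate
11 | dimethyl (E)-hex-3-enedioate | COC(=O)C/C=C/CC(=O)OC | starting material
12 | carbonyl oxide of methyl 3-oxopropanoate | COC(=O)CC=[O+][O-] | intermediate
13 | methyl 3-hydroperoxy-3-methoxypropanoate (racemic) | COC(=O)CC(OC)OO | intermediate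
14 | methyl 3-methoxy-3-[(triethylsilyl)peroxy]propanoate (racemic) | COC(=O)CC(OC)OO[Si](CC)(CC)CC | intermediate
15 | methyl 3-methoxy-3-{[(4S)-2,4-dimethyl-16-phenyl-1-(triethylsilyloxy)hexadec-1-en-4-yl]peroxy}propanoate | CC[Si](CC)(CC)OC=C(C)C[C@](C)(CCCCCCCCCCCCc1ccccc1)OOC(OC)CC(=O)OC | intermediate
16 | methyl 2-[(3S,4S,6S)-4-formyl-4,6-dimethyl-6-(12-phenyldodecyl)-1,2-dioxan-3-yl]acetate | C[C@]1(CCCCCCCCCCCCc2ccccc2)C[C@](C)(C=O)[C@H](CC(=O)OC)OO1 | intermediate
17 | methyl 2-[(3S,4S,6S)-4-(formyloxy)-4,6-dimethyl-6-(12-phenyldodecyl)-1,2-dioxan-3-yl]acetate | C[C@]1(CCCCCCCCCCCCc2ccccc2)C[C@](C)(OC=O)[C@H](CC(=O)OC)OO1 | intermediate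
18 | methyl 2-[(3S,4S,6S)-4-hydroxy-4,6-dimethyl-6-(12-phenyldodecyl)-1,2-dioxan-3-yl]acetate | C[C@]1(CCCCCCCCCCCCc2ccccc2)C[C@](C)(O)[C@H](CC(=O)OC)OO1 | intermediate
19 | plakortolide L, (3S,4aS,7aS)-3,4a-dimethyl-3-(12-phenyldodecyl)tetrahydro-3H-furo[3,2-c][1,2]dioxin-6(4H)-one | C[C@]1(CCCCCCCCCCCCc2ccccc2)C[C@]2(C)OC(=O)C[C@@H]2OO1 | target

**Step count and risks**
Total: 11 steps. Longest linear sequence: 8 steps (1, 3, 4, 5, 6, 9, 10, 11).

1. Step 9 (proposed method). What may go wrong: ionisation at C6 before the peroxide attacks (loss of stereochemical fidelity, elimination), insufficient facial discrimination by the counteranion in the ring closure, intermolecular Mukaiyama aldol addition of 15 to unreacted 10, and oxygen transfer from the silyl peroxide to the aldehyde. Fallback with known chemistry, setting out from 3 and coming back at 19: 3 is alkynylated with lithium acetylide–ethylenediamine in DMSO to 14-phenyltetradec-1-yne F1; bromoboration with B-bromo-9-borabicyclo[3.3.1]nonane and protonolysis with AcOH give 2-bromo-14-phenyltetradec-1-ene F2; Mg in THF converts it into (14-phenyltetradec-1-en-2-yl)magnesium bromide F3, which opens commercial (R)-2-methylglycidol at its CH2 terminus under CuI catalysis to give (2S)-2-methyl-4-methylidene-16-phenylhexadecane-1,2-diol F4, the carrier of the C4 stereocentre; Parikh–Doering oxidation of the primary alcohol gives (2S)-2-hydroxy-2-methyl-4-methylidene-16-phenylhexadecanal F5; Still–Gennari olefination gives methyl (2Z,4S)-4-hydroxy-4-methyl-6-methylidene-18-phenyloctadec-2-enoate F6, which lactonises in the flask to (5S)-5-methyl-5-(2-methylidene-14-phenyltetradecyl)furan-2(5H)-one F7; Mukaiyama–Isayama hydroperoxysilylation (Co(thd)2, thd = 2,2,6,6-tetramethylheptane-3,5-dionate, O2, Et3SiH) of the 1,1-disubstituted alkene gives (5S)-5-methyl-5-{2-methyl-14-phenyl-2-[(triethylsilyl)peroxy]tetradecyl}furan-2(5H)-one F8 as both side-chain epimers; HCl in MeOH frees (5S)-5-(2-hydroperoxy-2-methyl-14-phenyltetradecyl)-5-methylfuran-2(5H)-one F9; Et2NH then closes the 1,2-dioxane by oxa-Michael addition to the butenolide, cis-fused by necessity, to give 19 together with 6-epi-plakortolide L F10, from which it is separated by chromatography. This fallback gives up control at C6.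

2. Step 10. What may go wrong: hydride migration instead of C4 migration in the Criegee adduct (over-oxidation to the carboxylic acid), favoured because the β-peroxy substituent lowers the migratory aptitude of C4. Fallback, setting out from 16 and coming back at 19 through 18: Pinnick oxidation (NaClO2, NaH2PO4, 2-methylbut-2-ene) gives (3S,4S,6S)-3-(2-methoxy-2-oxoethyl)-4,6-dimethyl-6-(12-phenyldodecyl)-1,2-dioxane-4-carboxylic acid F11, the very product of hydride migration; DCC coupling with mCPBA gives the mixed diacyl peroxide 3-chlorobenzoyl (3S,4S,6S)-3-(2-methoxy-2-oxoethyl)-4,6-dimethyl-6-(12-phenyldodecyl)-1,2-dioxane-4-carbonyl peroxide F12; on warming in MeCN it undergoes the carboxy-inversion rearrangement (1,2-shift of C4 from carbon to oxygen within an ion pair, with retention) to the mixed carbonic anhydride (3S,4S,6S)-3-(2-methoxy-2-oxoethyl)-4,6-dimethyl-6-(12-phenyldodecyl)-1,2-dioxan-4-yl 3-chlorobenzoyl carbonate F13; methanolysis (MeOH, catalytic TsOH) releases 18, which lactonises to 19 as in step 11.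

3. Step 5. What may go wrong: slow or poorly face-selective methylene transfer to the hindered tetrasubstituted alkene. Fallback, setting out from 8 and coming back at 9: Furukawa-modified Simmons–Smith cyclopropanation (Et2Zn, CH2I2, CH2Cl2; hydroxyl-directed and stereospecific but racemic) gives racemic [(1R*,2R*)-1,2-dimethyl-2-(12-phenyldodecyl)cyclopropyl]methanol F14, and preparative chiral-phase supercritical fluid chromatography separates the enantiomers and returns 9.

**Further compounds**
F1 | step 9 | 14-phenyltetradec-1-yne | C#CCCCCCCCCCCCCc1ccccc1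
F2 | step 9 | 2-bromo-14-phenyltetradec-1-ene | C=C(Br)CCCCCCCCCCCCc1ccccc1
F3 | step 9 | (14-phenyltetradec-1-en-2-yl)magnesium bromide | C=C([Mg]Br)CCCCCCCCCCCCc1ccccc1
F4 | step 9 | (2S)-2-methyl-4-methylidene-16-phenylhexadecane-1,2-diol | OC[C@@](C)(O)CC(=C)CCCCCCCCCCCCc1ccccc1
F5 | step 9 | (2S)-2-hydroxy-2-methyl-4-methylidene-16-phenylhexadecanal | O=C[C@@](C)(O)CC(=C)CCCCCCCCCCCCc1ccccc1
F6 | step 9 | methyl (2Z,4S)-4-hydroxy-4-methyl-6-methylidene-18-phenyloctadec-2-enoate | COC(=O)/C=C\[C@@](C)(O)CC(=C)CCCCCCCCCCCCc1ccccc1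
F7 | step 9 | (5S)-5-methyl-5-(2-methylidene-14-phenyltetradecyl)furan-2(5H)-one | O=C1C=C[C@](C)(CC(=C)CCCCCCCCCCCCc2ccccc2)O1
F8 | step 9 | (5S)-5-methyl-5-{2-methyl-14-phenyl-2-[(triethylsilyl)peroxy]tetradecyl}furan-2(5H)-one (both side-chain epimers) | O=C1C=C[C@](C)(CC(C)(OO[Si](CC)(CC)CC)CCCCCCCCCCCCc2ccccc2)O1
F9 | step 9 | (5S)-5-(2-hydroperoxy-2-methyl-14-phenyltetradecyl)-5-methylfuran-2(5H)-one (both side-chain epimers) | O=C1C=C[C@](C)(CC(C)(OO)CCCCCCCCCCCCc2ccccc2)O1
F10 | step 9 | 6-epi-plakortolide L, (3R,4aS,7aS)-3,4a-dimethyl-3-(12-phenyldodecyl)tetrahydro-3H-furo[3,2-c][1,2]dioxin-6(4H)-one | C[C@@]1(CCCCCCCCCCCCc2ccccc2)C[C@]2(C)OC(=O)C[C@@H]2OO1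
F11 | step 10 | (3S,4S,6S)-3-(2-methoxy-2-oxoethyl)-4,6-dimethyl-6-(12-phenyldodecyl)-1,2-dioxane-4-carboxylic acid | C[C@]1(CCCCCCCCCCCCc2ccccc2)C[C@](C)(C(=O)O)[C@H](CC(=O)OC)OO1
F12 | step 10 | 3-chlorobenzoyl (3S,4S,6S)-3-(2-methoxy-2-oxoethyl)-4,6-dimethyl-6-(12-phenyldodecyl)-1,2-dioxane-4-carbonyl peroxide | C[C@]1(CCCCCCCCCCCCc2ccccc2)C[C@](C)(C(=O)OOC(=O)c3cccc(Cl)c3)[C@H](CC(=O)OC)OO1
F13 | step 10 | (3S,4S,6S)-3-(2-methoxy-2-oxoethyl)-4,6-dimethyl-6-(12-phenyldodecyl)-1,2-dioxan-4-yl 3-chlorobenzoyl carbonate | C[C@]1(CCCCCCCCCCCCc2ccccc2)C[C@](C)(OC(=O)OC(=O)c3cccc(Cl)c3)[C@H](CC(=O)OC)OO1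
F14 | step 5 | racemic [(1R*,2R*)-1,2-dimethyl-2-(12-phenyldodecyl)cyclopropyl]methanol | C[C@@]1(CCCCCCCCCCCCc2ccccc2)C[C@@]1(C)CO.C[C@]1(CCCCCCCCCCCCc2ccccc2)C[C@]1(C)CO
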